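## Retrosynthetic overview

1. The tetronic acid is unmasked last by O‑demethylation; the (Z)‑C5=C1′ ylidene comes from aldol addition/mesylate elimination of lithiated 4‑methoxy‑3‑methylfuranone onto an (R)‑α‑methyl aldehyde.
2. Key disconnection: the C3′–C4′ sp3–sp3 bond next to the stereocentre, made by a Ni‑catalysed radical alkyl–alkyl Suzuki coupling. The primary radical comes from unprotected (S)‑3‑bromo‑2‑methylpropan‑1‑ol, which supplies C2′ with its configuration; the partner is the homoallyl‑9‑BBN from an (E)‑1,3‑diene.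
3. The (E)‑trisubstituted olefin comes from syn‑hydrozirconation of a 2‑alkyne followed by Negishi vinylation.
4. The alkyne is attached to 4‑bromo‑2‑(furan‑3‑ylmethyl)furan by Negishi coupling; that bromide comes from 3‑furyllithium + 4‑bromofurfural and ionic deoxygenation.
5. Ring order: no ring is built. Both furans and the tetronate ring are bought intact; the two furans are joined first (steps 1–2) and the tetronate is attached last (step 8).

Assumption: the SMILES is read as 5Z, 2′R, 6′E (side chain numbered C1′ = ylidene CH … C9′ = CH2 on the furan); 3‑methyltetronic acid, 5‑bromopent‑2‑yne and (S)‑3‑bromo‑2‑methylpropan‑1‑ol are taken as catalogue chemicals.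

## Route

**Step 1**
Reactants: 1 3‑bromofuran; 2 4‑bromofuran‑2‑carbaldehyde
Product: 3 (4‑bromofuran‑2‑yl)(furan‑3‑yl)methanol (racemic)
Conditions: 1, n‑BuLi, THF, −78 °C, 20 min; then 2, −78 °C; aq. NH4Cl
Reagents that add atoms: none
Why: Br/Li exchange gives 3‑furyllithium (kept at −78 °C so it does not isomerise to the 2‑lithio species), which adds 1,2 to the aldehyde faster than it exchanges with the C4–Br; the carbinol centre is removed in step 2.

**Step 2**
Reactants: 3
Product: 4 4‑bromo‑2‑(furan‑3‑ylmethyl)furan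
Conditions: Et3SiH, TFA, CH2Cl2, −20 → 0 °C
Reagents that add atoms: none
Why: Ionic hydrogenation; the bis‑heteroaryl carbinol ionises readily and the cation is trapped by silane hydride, while the C–Br bond is inert and low temperature limits furan oligomerisation.

**Step 3**
Reactants: 4; 5 5‑bromopent‑2‑yne
Product: 6 2‑(furan‑3‑ylmethyl)‑4‑(pent‑3‑yn‑1‑yl)furan
Conditions: 5, Zn dust, LiCl, THF, 50 °C; then 4, Pd(OAc)2 (2 mol %), SPhos (4 mol %), THF, 50 °C
Reagents that add atoms: none
Why: Negishi sp2–sp3 coupling of the homopropargylzinc bromide with the 3‑type bromofuran; the 2,4‑substitution pattern is fixed by the starting bromide and the internal alkyne is inert.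

**Step 4**
Reactants: 6; 7 vinyl bromide
Product: 8 2‑(furan‑3‑ylmethyl)‑4‑[(3E)‑4‑methylhexa‑3,5‑dien‑1‑yl]furan
Conditions: Cp2Zr(H)Cl (1.6 equiv), THF, rt → 40 °C; then ZnCl2, Pd(PPh3)4 (5 mol %), 7 (1 M in THF, excess), rt
Reagents that add atoms: none
Why: Syn‑hydrozirconation under equilibrating conditions (excess Schwartz reagent) puts Zr on the methyl‑bearing alkyne carbon, and ZnCl2‑assisted Negishi alkenyl–alkenyl coupling with retention sets the 3E trisubstituted olefin.

**Step 5 (key step)**
Reactants: 8; 9 (S)‑3‑bromo‑2‑methylpropan‑1‑ol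
Product: 10 (2R,6E)‑9‑[5‑(furan‑3‑ylmethyl)furan‑3‑yl]‑2,6‑dimethylnon‑6‑en‑1‑ol
Conditions: 8, 9‑BBN, THF, rt; then 9 (OH pre‑masked with 1 equiv 9‑BBN), NiCl2·glyme (10 mol %), trans‑N,N′‑dimethylcyclohexane‑1,2‑diamine (12 mol %), KOt‑Bu, i‑BuOH, dioxane, rt; ethanolamine work‑up
Reagents that add atoms: none
Why: Ni/diamine alkyl–alkyl Suzuki–Miyaura coupling: 9‑BBN adds only to the terminal vinyl group (B on CH2), and alkyl‑Ni(I) abstracts Br from 9 to give the primary C3 radical, which recombines at nickel and reductively eliminates the C3–C4 bond; the radical is β to the stereocentre, so the (S)‑bromide delivers the 2R centre untouched (the descriptor changes only through CIP priorities).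

**Step 6**
Reactants: 10
Product: 11 (2R,6E)‑9‑[5‑(furan‑3‑ylmethyl)furan‑3‑yl]‑2,6‑dimethylnon‑6‑enal
Conditions: Dess–Martin periodinane, NaHCO3, CH2Cl2, 0 °C → rt; used crude
Reagents that add atoms: none
Why: Buffered Dess–Martin oxidation gives the α‑chiral aldehyde without epimerisation and leaves the furans and the olefin alone.

**Step 7**
Reactants: 12 3‑methyltetronic acid (4‑hydroxy‑3‑methylfuran‑2(5H)‑one)
Product: 13 4‑methoxy‑3‑methylfuran‑2(5H)‑one
Conditions: Me2SO4, K2CO3, acetone, reflux
Reagents that add atoms: dimethyl sulfate, COS(=O)(=O)OC (adds the O‑CH3)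
Why: O‑alkylation of the vinylogous acid gives the 4‑methyl ether (C3 is blocked by methyl), masking the acidic OH so that C5 can be lithiated.

**Step 8**
Reactants: 11; 13
Product: 14 (5Z)‑5‑{(2R,6E)‑9‑[5‑(furan‑3‑ylmethyl)furan‑3‑yl]‑2,6‑dimethylnon‑6‑en‑1‑ylidene}‑4‑methoxy‑3‑methylfuran‑2(5H)‑one
Conditions: 13, LDA, THF, −78 °C; 11, −78 °C; then MsCl, Et3N, −78 → 0 °C; then DBU, rt (one pot)
Reagents that add atoms: none
Why: Aldol addition of the C5‑lithiated methyl tetronate, in‑situ mesylation and E1cB elimination give the thermodynamically preferred Z‑ylidene (chain anti to the C4–OMe); the aldehyde is not enolised at −78 °C, so C2′ stays R.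

**Step 9**
Reactants: 14
Product: 15 target, (5Z)‑5‑{(2R,6E)‑9‑[5‑(furan‑3‑ylmethyl)furan‑3‑yl]‑2,6‑dimethylnon‑6‑en‑1‑ylidene}‑4‑hydroxy‑3‑methylfuran‑2(5H)‑one
Conditions: n‑PrSLi (n‑PrSH, n‑BuLi), HMPA, rt; cold pH 3 work‑up
Reagents that add atoms: none
Why: SN2 O‑demethylation of the vinylogous methyl ester by a soft thiolate frees the tetronic acid without acid, so the furans, both olefin geometries and the stereocentre are preserved.

## Compound list

1 | 3‑bromofuran | Brc1ccoc1 | starting material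
2 | 4‑bromofuran‑2‑carbaldehyde | O=Cc1cc(Br)co1 | starting material
3 | (4‑bromofuran‑2‑yl)(furan‑3‑yl)methanol (racemic) | OC(c1ccoc1)c1cc(Br)co1 | intermediate
4 | 4‑bromo‑2‑(furan‑3‑ylmethyl)furan | Brc1coc(Cc2ccoc2)c1 | intermediate
5 | 5‑bromopent‑2‑yne | CC#CCCBr | starting material
6 | 2‑(furan‑3‑ylmethyl)‑4‑(pent‑3‑yn‑1‑yl)furan | CC#CCCc1coc(Cc2ccoc2)c1 | intermediate
7 | vinyl bromide | C=CBr | starting material
8 | 2‑(furan‑3‑ylmethyl)‑4‑[(3E)‑4‑methylhexa‑3,5‑dien‑1‑yl]furan | C=C/C(C)=C/CCc1coc(Cc2ccoc2)c1 | intermediate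
9 | (S)‑3‑bromo‑2‑methylpropan‑1‑ol | OC[C@H](C)CBr | starting material
10 | (2R,6E)‑9‑[5‑(furan‑3‑ylmethyl)furan‑3‑yl]‑2,6‑dimethylnon‑6‑en‑1‑ol | OC[C@H](C)CCC/C(C)=C/CCc1coc(Cc2ccoc2)c1 | intermediate
11 | (2R,6E)‑9‑[5‑(furan‑3‑ylmethyl)furan‑3‑yl]‑2,6‑dimethylnon‑6‑enal | O=C[C@H](C)CCC/C(C)=C/CCc1coc(Cc2ccoc2)c1 | intermediate
12 | 3‑methyltetronic acid | CC1=C(O)COC1=O | starting material
13 | 4‑methoxy‑3‑methylfuran‑2(5H)‑one | COC1=C(C)C(=O)OC1 | intermediate
14 | (5Z)‑5‑{(2R,6E)‑9‑[5‑(furan‑3‑ylmethyl)furan‑3‑yl]‑2,6‑dimethylnon‑6‑en‑1‑ylidene}‑4‑methoxy‑3‑methylfuran‑2(5H)‑one | CC1=C(OC)/C(=C/[C@H](C)CCC/C(C)=C/CCc2coc(Cc3ccoc3)c2)OC1=O | intermediate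
15 | (5Z)‑5‑{(2R,6E)‑9‑[5‑(furan‑3‑ylmethyl)furan‑3‑yl]‑2,6‑dimethylnon‑6‑en‑1‑ylidene}‑4‑hydroxy‑3‑methylfuran‑2(5H)‑one | CC1=C(O)/C(=C/[C@H](C)CCC/C(C)=C/CCc2coc(Cc3ccoc3)c2)OC1=O | target

## Summary

Total steps: 9. Longest linear sequence: 8 (steps 1–6, 8, 9); step 7 is a one‑step side branch.

Steps most likely to fail, with fallbacks:

1. **Step 5.** The homoallyl–Ni intermediate could β‑H eliminate towards π‑allyl or isomerised products, radical generation from a β‑branched primary bromide may be slow, and the free alcohol of 9 could interfere or close to an oxetane. Fallback: move the union to the sp2–sp3 bond C5′–C6′. Quench the vinylzirconium from 6 with I2 to give the (E)‑vinyl iodide, and couple it by Pd B‑alkyl Suzuki with the 9‑BBN adduct of (R)‑2‑methylpent‑4‑en‑1‑ol (LiAlH4 reduction of (R)‑2‑methylpent‑4‑enoic acid); this gives 10 directly.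
2. **Step 4.** Hydrozirconation of a 2‑alkyne carrying an unbranched chain is expected to give roughly 9:1 regioselectivity, and the minor diene would be hard to separate. Fallback: build the olefin by carbonyl olefination. Heck reaction of 4 with allyl alcohol gives the 3‑arylpropanal; HWE with triethyl 2‑phosphonopropionate gives the E‑enoate; DIBAL, MnO2 and Ph3P=CH2 then give the same diene 8.
3. **Step 9.** The thiolate could add in conjugate fashion or isomerise the C5=C1′ bond, and the product is acid‑ and air‑sensitive. Fallback: change the enol protecting group to allyl (3‑methyltetronic acid + allyl alcohol, Mitsunobu), run step 8 unchanged, and finish with Pd(PPh3)4/morpholine deallylation at room temperature.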